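## Retrosynthetic overview

1. Feature: the isovaleryl ring is a fully substituted benzene whose three oxygen-bearing carbons have different neighbours. The C–OCH3 lies between C–CH3 and C–acyl, one C–OH lies between C–CH3 and the bridge-bearing carbon, and the other C–OH lies between the bridge-bearing carbon and C–acyl. Each oxygen is therefore brought in on its own carbon and not differentiated on a preformed triol.
2. Last disconnection: three O-benzyl groups, removed by neutral hydrogenolysis, because the ArCH2Ar bridge of such dimers exchanges its halves in acid or base.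
3. Key disconnection: the isovaleryl ring is cut at C(OCH3)–C(acyl) and at C(bridge-bearing)–C(O-benzyl). This gives 1-benzyloxy-5-methylhex-1-yn-3-one and a 1,1-dimethoxy-2-methyl-3-silyloxy-1,3-diene that already carries the isobutyryl ring on its terminal CH2.
4. The diene comes from the hexasubstituted isobutyryl-ring benzaldehyde and 4,4-dimethoxy-3-methylbut-3-en-2-one by aldol condensation and then 1,4-hydrosilylation. The ynone comes from benzyl alcohol, trichloroethylene and isovaleraldehyde.
5. Ring order: the isobutyryl ring is bought as 5-methoxyresorcinol and filled by three directed lithiations, bridge carbon first, which makes the other two positions equivalent. The isovaleryl ring is the only ring formed, and it is formed last.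

Key step: step 14

Remark: the target has no stereocentre, axis or stereogenic double bond. It is achiral, so no step has to control absolute configuration.

## Route

Step 1
Reactants: 1 5-methoxyresorcinol
Product: 2 1-methoxy-3,5-bis(methoxymethoxy)benzene
Conditions: NaH, MOMCl, DMF, 0 → 23 °C
Reagents that add atoms: chloromethyl methyl ether, COCCl
Why: Williamson-type ether formation on both phenoxides installs the two strongest ortho-directing groups of the ring and leaves the pre-set methyl ether untouched.

Step 2
Reactants: 2 1-methoxy-3,5-bis(methoxymethoxy)benzene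
Product: 4 4-methoxy-2,6-bis(methoxymethoxy)benzaldehyde, via aryllithium 3 (not isolated)
Conditions: n-BuLi, THF, 0 °C; DMF, 0 → 23 °C; H2O
Reagents that add atoms: N,N-dimethylformamide, CN(C)C=O
Why: In this directed ortho-metalation the carbon between the two chelating OCH2OCH3 groups is lithiated in preference to the carbons next to the weaker OCH3 director, so formylation fixes the future bridge carbon para to the methoxy group and makes the two remaining ring CH positions equivalent.

Step 3
Reactants: 4 4-methoxy-2,6-bis(methoxymethoxy)benzaldehyde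
Product: 7 4-methoxy-3-methyl-2,6-bis(methoxymethoxy)benzaldehyde, via lithium amino alkoxide 5 (not isolated), via ring-lithiated amino alkoxide 6 (not isolated)
Conditions: 1-methylpiperazine, n-BuLi, THF, −20 °C; 4; n-BuLi, −20 → 0 °C; MeI, −78 → 23 °C; H2O
Reagents that add atoms: iodomethane, CI
Why: Addition of the lithium amide masks the aldehyde in situ as an α-amino alkoxide, directed ortho-metalation then takes one of the two equivalent CH positions between OCH3 and OCH2OCH3, and methylation followed by aqueous release of the aldehyde should give a single regioisomer.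

Step 4
Reactants: 7 4-methoxy-3-methyl-2,6-bis(methoxymethoxy)benzaldehyde; 8 N-methoxy-N,2-dimethylpropanamide
Product: 11 4-methoxy-3-methyl-5-(2-methylpropanoyl)-2,6-bis(methoxymethoxy)benzaldehyde, via lithium amino alkoxide 9 (not isolated), via ring-lithiated amino alkoxide 10 (not isolated)
Conditions: 1-methylpiperazine, n-BuLi, THF, −20 °C; 7; n-BuLi, −20 → 0 °C; 8, −78 → 0 °C; H2O
Reagents that add atoms: none
Why: The same in situ α-amino alkoxide masking lets the last ring CH, again flanked by two alkoxy directors, be lithiated, and the Weinreb ketone synthesis stops at the ketone because the chelated tetrahedral adduct survives until work-up.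

Step 5
Reactants: 11 4-methoxy-3-methyl-5-(2-methylpropanoyl)-2,6-bis(methoxymethoxy)benzaldehyde
Product: 12 2,6-dihydroxy-4-methoxy-3-methyl-5-(2-methylpropanoyl)benzaldehyde
Conditions: HCl (cat.), MeOH, 50 °C; aqueous work-up
Reagents that add atoms: none
Why: Acid-catalysed acetal exchange removes both MOM groups at the monomer stage, where there is no methylene bridge for acid to scramble, and the aryl methyl ether is inert.

Step 6
Reactants: 12 2,6-dihydroxy-4-methoxy-3-methyl-5-(2-methylpropanoyl)benzaldehyde
Product: 13 2,6-bis(benzyloxy)-4-methoxy-3-methyl-5-(2-methylpropanoyl)benzaldehyde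
Conditions: BnBr, K2CO3, DMF, 50 °C
Reagents that add atoms: benzyl bromide, BrCc1ccccc1
Why: Williamson ether synthesis in a dipolar aprotic solvent favours O- over C-alkylation of the acidic chelated phenols and installs groups that can later leave under neutral hydrogenolysis.

Step 7
Reactants: 14 trimethyl orthopropionate
Product: 15 1,1-dimethoxyprop-1-ene
Conditions: Al(Ot-Bu)3 (one Ot-Bu per ortho ester), neat, reflux, slow fractional distillation
Reagents that add atoms: none
Why: Aluminium-alkoxide-mediated dealcoholation of an ortho ester bearing an α-hydrogen is the classical route to alkylketene acetals, and the volatile product is distilled out as it forms.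

Step 8
Reactants: 15 1,1-dimethoxyprop-1-ene (two equivalents); 16 acetyl chloride
Product: 17 4,4-dimethoxy-3-methylbut-3-en-2-one
Conditions: Et2O, 0 → 35 °C; fractional distillation
Reagents that add atoms: none
Why: C-acylation of a ketene acetal by an acid chloride gives an acylated dimethoxycarbenium ion, which loses its doubly activated proton to a second molecule of ketene acetal (the HCl trap) to give the acylketene acetal.

Step 9
Reactants: 17 4,4-dimethoxy-3-methylbut-3-en-2-one; 13 2,6-bis(benzyloxy)-4-methoxy-3-methyl-5-(2-methylpropanoyl)benzaldehyde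
Product: 21 (1E)-1-[2,6-bis(benzyloxy)-4-methoxy-3-methyl-5-(2-methylpropanoyl)phenyl]-5,5-dimethoxy-4-methylpenta-1,4-dien-3-one, via lithium dienolate 18 (not isolated), via lithium aldolate 19 (not isolated), via benzylic mesylate 20 (not isolated)
Conditions: LDA, THF, −78 °C; 13, −78 °C; MsCl, −78 → 0 °C; DBU, 0 → 23 °C
Reagents that add atoms: none
Why: Kinetic α′-deprotonation of the vinylogous carbonate (its only acidic CH), aldol addition to the non-enolisable aldehyde and E1cB loss of mesylate amount to a stepwise Claisen–Schmidt condensation that should give the E-enone under anhydrous, non-acidic conditions that spare the ketene acetal.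

Step 10
Reactants: 21 (1E)-1-[2,6-bis(benzyloxy)-4-methoxy-3-methyl-5-(2-methylpropanoyl)phenyl]-5,5-dimethoxy-4-methylpenta-1,4-dien-3-one
Product: 22 1-{2,4-bis(benzyloxy)-3-[(2Z)-5,5-dimethoxy-4-methyl-3-(triethylsilyloxy)penta-2,4-dien-1-yl]-6-methoxy-5-methylphenyl}-2-methylpropan-1-one
Conditions: Et3SiH, RhCl(PPh3)3 (2 mol %), benzene, 50 °C; filtration through basic alumina, used at once
Reagents that add atoms: triethylsilane, CC[SiH](CC)CC
Why: Rhodium-catalysed 1,4-hydrosilylation of an enone with a monohydrosilane delivers H to the styryl β-carbon and silicon to oxygen through the s-cis enone and so gives the Z silyl enol ether directly, while the tetrasubstituted ketene-acetal alkene cannot bind the metal and the enolisable isobutyryl ketone never meets base or a silylating agent.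

Step 11
Reactants: 23 benzyl alcohol; 24 trichloroethylene
Product: 26 benzyl (E)-1,2-dichlorovinyl ether, via dichloroacetylene 25 (not isolated)
Conditions: KH, THF, 0 °C; 24, −50 → 23 °C
Reagents that add atoms: none
Why: Alkoxide-induced dehydrochlorination to dichloroacetylene followed by anti addition of the alcohol gives the E-1,2-dichlorovinyl ether, the standard entry to ynol ethers.

Step 12
Reactants: 26 benzyl (E)-1,2-dichlorovinyl ether; 27 isovaleraldehyde
Product: 30 1-(benzyloxy)-5-methylhex-1-yn-3-ol (racemic), via benzyl chloroethynyl ether 28 (not isolated), via lithium benzyloxyacetylide 29 (not isolated)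
Conditions: n-BuLi (2.2 equiv), Et2O, −78 → −40 °C; 27, −78 °C; H2O
Reagents that add atoms: none
Why: Deprotonation with β-elimination and then chlorine–lithium exchange convert the dichlorovinyl ether into the lithium alkoxyacetylide, whose 1,2-addition to the aldehyde gives the racemic propargylic alcohol, and its stereocentre is removed in the next step.

Step 13
Reactants: 30 1-(benzyloxy)-5-methylhex-1-yn-3-ol
Product: 31 1-(benzyloxy)-5-methylhex-1-yn-3-one
Conditions: activated MnO2, CH2Cl2, 0 → 23 °C; kept cold, used at once
Reagents that add atoms: none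
Why: Neutral heterogeneous MnO2 oxidation of a propargylic alcohol avoids the acid that would trigger Meyer–Schuster rearrangement or hydration of the ynol ether.

Step 14
Reactants: 22 1-{2,4-bis(benzyloxy)-3-[(2Z)-5,5-dimethoxy-4-methyl-3-(triethylsilyloxy)penta-2,4-dien-1-yl]-6-methoxy-5-methylphenyl}-2-methylpropan-1-one; 31 1-(benzyloxy)-5-methylhex-1-yn-3-one
Product: 34 1-[2-(benzyloxy)-3-{[2,6-bis(benzyloxy)-4-methoxy-3-methyl-5-(2-methylpropanoyl)phenyl]methyl}-4-hydroxy-6-methoxy-5-methylphenyl]-3-methylbutan-1-one, via cyclohexadiene ketal 32 (not isolated), via triethylsilyl ether 33 (not isolated)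
Conditions: TESOTf (1.2 equiv), 2,6-di-tert-butylpyridine (1.5 equiv), CH2Cl2, −78 → −20 °C; then TBAF, AcOH, THF, 0 °C
Reagents that add atoms: none
Why: Proposed new method: TESOTf silylates the carbonyl oxygen of the push–pull ynone 31, the resulting cumulenic oxocarbenium ion is attacked at its benzyloxy-bearing carbon by C4 of diene 22 (the CH that carries the CH2–aryl group and receives the push of all three oxygen donors), and the silyl allenol ether so formed closes through its central carbon onto the dimethoxycarbenium carbon C1, so the two new ring bonds are C4–C(OBn) and C1–C(acyl). The benzene ring is thus closed by a stepwise, highly asynchronous [4+2] (Mukaiyama–Michael addition, then six-membered closure of a carbon nucleophile on a dialkoxycarbenium ion) to ketal 32; TESOTf then ionises one ketal methoxy group, the hindered pyridine takes the C4 proton, and buffered fluoride unmasks the phenol of 33. The closest known reactions are the thermal Diels–Alder/aromatisation of 1,1-dimethoxy-3-silyloxybutadienes with acetylenic esters and ketones and the silyl-triflate-promoted Mukaiyama–Michael addition of silyl dienol ethers; what has not been shown is a β-alkoxy ynone as the two-carbon partner of a 2,4-disubstituted diene of this class. A halide-free silyl Lewis acid at low temperature replaces heat because benzyl alkynyl ethers undergo a [3,3] shift on mild heating, because the donor-substituted alkyne is too weak a dienophile below that, and because halide would dealkylate the O-benzyl oxonium ion. The selectivity needed is regioselectivity, and it is secured by matched polarity (the most nucleophilic diene terminus C4 meets the only strongly electrophilic alkyne carbon), while closure through C2 onto the ketone is a dead end because the C2 methyl group forbids aromatisation. The one new stereocentre (C4 of 32) is racemic and is erased on aromatisation; the Z enol ether keeps CH2–aryl on the outside of the s-cis diene, and the 2-methyl/3-silyloxy pair destabilises the s-trans form by allylic strain.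

Step 15
Reactants: 34 1-[2-(benzyloxy)-3-{[2,6-bis(benzyloxy)-4-methoxy-3-methyl-5-(2-methylpropanoyl)phenyl]methyl}-4-hydroxy-6-methoxy-5-methylphenyl]-3-methylbutan-1-one
Product: 35 1-[3-{[2,6-dihydroxy-4-methoxy-3-methyl-5-(2-methylpropanoyl)phenyl]methyl}-2,4-dihydroxy-6-methoxy-5-methylphenyl]-3-methylbutan-1-one (target)
Conditions: H2 (1 atm), 10% Pd/C, EtOAc, 23 °C
Reagents that add atoms: none
Why: Catalytic hydrogenolysis cleaves the three aryl benzyl ethers under neutral conditions, so the methylene bridge cannot exchange its halves, and the hydrogen-bonded aryl ketones and the diarylmethane should not be reduced at 1 atm.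

## Compound list

1 | 5-methoxyresorcinol | COc1cc(O)cc(O)c1 | starting material
2 | 1-methoxy-3,5-bis(methoxymethoxy)benzene | COCOc1cc(OC)cc(OCOC)c1 | intermediate
3 | [4-methoxy-2,6-bis(methoxymethoxy)phenyl]lithium | [Li]c1c(OCOC)cc(OC)cc1OCOC | intermediate
4 | 4-methoxy-2,6-bis(methoxymethoxy)benzaldehyde | O=Cc1c(OCOC)cc(OC)cc1OCOC | intermediate
5 | lithium α-(4-methylpiperazin-1-yl) alkoxide of 4 | [Li]OC(N1CCN(C)CC1)c1c(OCOC)cc(OC)cc1OCOC | intermediate
6 | 3-lithio derivative of 5 | [Li]OC(N1CCN(C)CC1)c1c(OCOC)c([Li])c(OC)cc1OCOC | intermediate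
7 | 4-methoxy-3-methyl-2,6-bis(methoxymethoxy)benzaldehyde | O=Cc1c(OCOC)c(C)c(OC)cc1OCOC | intermediate
8 | N-methoxy-N,2-dimethylpropanamide | CON(C)C(=O)C(C)C | starting material
9 | lithium α-(4-methylpiperazin-1-yl) alkoxide of 7 | [Li]OC(N1CCN(C)CC1)c1c(OCOC)c(C)c(OC)cc1OCOC | intermediate
10 | 5-lithio derivative of 9 | [Li]OC(N1CCN(C)CC1)c1c(OCOC)c(C)c(OC)c([Li])c1OCOC | intermediate
11 | 4-methoxy-3-methyl-5-(2-methylpropanoyl)-2,6-bis(methoxymethoxy)benzaldehyde | O=Cc1c(OCOC)c(C)c(OC)c(C(=O)C(C)C)c1OCOC | intermediate
12 | 2,6-dihydroxy-4-methoxy-3-methyl-5-(2-methylpropanoyl)benzaldehyde | O=Cc1c(O)c(C)c(OC)c(C(=O)C(C)C)c1O | intermediate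
13 | 2,6-bis(benzyloxy)-4-methoxy-3-methyl-5-(2-methylpropanoyl)benzaldehyde | O=Cc1c(OCc2ccccc2)c(C)c(OC)c(C(=O)C(C)C)c1OCc1ccccc1 | intermediate
14 | trimethyl orthopropionate | CCC(OC)(OC)OC | starting material
15 | 1,1-dimethoxyprop-1-ene | CC=C(OC)OC | intermediate
16 | acetyl chloride | CC(=O)Cl | starting material
17 | 4,4-dimethoxy-3-methylbut-3-en-2-one | COC(OC)=C(C)C(C)=O | intermediate
18 | lithium 4,4-dimethoxy-3-methylbuta-1,3-dien-2-olate | [Li]OC(=C)C(C)=C(OC)OC | intermediate
19 | lithium aldolate of 18 and 13 (racemic) | [Li]OC(CC(=O)C(C)=C(OC)OC)c1c(OCc2ccccc2)c(C)c(OC)c(C(=O)C(C)C)c1OCc1ccccc1 | intermediate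
20 | methanesulfonate of the aldol (racemic) | CS(=O)(=O)OC(CC(=O)C(C)=C(OC)OC)c1c(OCc2ccccc2)c(C)c(OC)c(C(=O)C(C)C)c1OCc1ccccc1 | intermediate
21 | (1E)-1-[2,6-bis(benzyloxy)-4-methoxy-3-methyl-5-(2-methylpropanoyl)phenyl]-5,5-dimethoxy-4-methylpenta-1,4-dien-3-one | COC(OC)=C(C)C(=O)/C=C/c1c(OCc2ccccc2)c(C)c(OC)c(C(=O)C(C)C)c1OCc1ccccc1 | intermediate
22 | 1-{2,4-bis(benzyloxy)-3-[(2Z)-5,5-dimethoxy-4-methyl-3-(triethylsilyloxy)penta-2,4-dien-1-yl]-6-methoxy-5-methylphenyl}-2-methylpropan-1-one (key-step diene) | COC(OC)=C(C)/C(O[Si](CC)(CC)CC)=C/Cc1c(OCc2ccccc2)c(C)c(OC)c(C(=O)C(C)C)c1OCc1ccccc1 | intermediate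
23 | benzyl alcohol | OCc1ccccc1 | starting material
24 | trichloroethylene | ClC=C(Cl)Cl | starting material
25 | dichloroacetylene | ClC#CCl | intermediate
26 | benzyl (E)-1,2-dichlorovinyl ether | Cl/C=C(/Cl)OCc1ccccc1 | intermediate
27 | isovaleraldehyde | CC(C)CC=O | starting material
28 | benzyl chloroethynyl ether | ClC#COCc1ccccc1 | intermediate
29 | lithium benzyloxyacetylide | [Li]C#COCc1ccccc1 | intermediate
30 | 1-(benzyloxy)-5-methylhex-1-yn-3-ol (racemic) | CC(C)CC(O)C#COCc1ccccc1 | intermediate
31 | 1-(benzyloxy)-5-methylhex-1-yn-3-one (key-step ynone) | CC(C)CC(=O)C#COCc1ccccc1 | intermediate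
32 | primary [4+2] adduct, 6,6-dimethoxycyclohexa-1,4-diene ketal (racemic at the CH carbon) | COC1(OC)C(C)=C(O[Si](CC)(CC)CC)C(Cc2c(OCc3ccccc3)c(C)c(OC)c(C(=O)C(C)C)c2OCc2ccccc2)C(OCc2ccccc2)=C1C(=O)CC(C)C | intermediate
33 | O-triethylsilyl ether of 34 | COc1c(C)c(O[Si](CC)(CC)CC)c(Cc2c(OCc3ccccc3)c(C)c(OC)c(C(=O)C(C)C)c2OCc2ccccc2)c(OCc2ccccc2)c1C(=O)CC(C)C | intermediate
34 | tri-O-benzyl ether of the target | COc1c(C)c(O)c(Cc2c(OCc3ccccc3)c(C)c(OC)c(C(=O)C(C)C)c2OCc2ccccc2)c(OCc2ccccc2)c1C(=O)CC(C)C | intermediate
35 | 1-[3-{[2,6-dihydroxy-4-methoxy-3-methyl-5-(2-methylpropanoyl)phenyl]methyl}-2,4-dihydroxy-6-methoxy-5-methylphenyl]-3-methylbutan-1-one | COc1c(C)c(O)c(Cc2c(O)c(C)c(OC)c(C(=O)C(C)C)c2O)c(O)c1C(=O)CC(C)C | target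

## Step count and risks

Total step count: 15. Longest linear sequence: 10 (steps 1–6, 9, 10, 14, 15).

The three steps most likely to fail:

**Step 14 (Proposed new method).**
- What may go wrong: the silyl-activated ynol ether may lose its benzyl group, or the diene may be protonated or desilylated before any C–C bond forms. The addition may also stop at the open-chain Michael stage without ring closure.
- Where the fallback runs: it uses only known chemistry, sets out from 2 and 12, and rejoins the route at 35.
- Isovaleryl monomer: lithiation of 2 between the two MOM groups and quenching with Me3SiCl blocks that carbon as [4-methoxy-2,6-bis(methoxymethoxy)phenyl]trimethylsilane F1. A second directed lithiation with MeI gives [4-methoxy-3-methyl-2,6-bis(methoxymethoxy)phenyl]trimethylsilane F2. A third with N-methoxy-N,3-dimethylbutanamide gives 1-[6-methoxy-5-methyl-2,4-bis(methoxymethoxy)-3-(trimethylsilyl)phenyl]-3-methylbutan-1-one F3. HCl in methanol removes both MOM groups and, by protodesilylation, the silyl block. This gives 1-(2,4-dihydroxy-6-methoxy-5-methylphenyl)-3-methylbutan-1-one F4, whose only free ring carbon lies between the two hydroxyls.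
- Coupling: NaBH4 reduction of 12 at 0 °C gives 1-[2,4-dihydroxy-3-(hydroxymethyl)-6-methoxy-5-methylphenyl]-2-methylpropan-1-one F5. Gentle warming of F5 with an excess of F4 joins the halves by ortho-quinone methide formation and Friedel–Crafts-type capture, the classical way to methylene-bis(acylphloroglucinols), and gives 35 directly.
- Cost: exchange of the halves may occur and the symmetrical dimers would then have to be separated.

**Step 10.**
- What may go wrong: hydride delivery to the hindered styryl β-carbon may be slow, so that 1,2-hydrosilylation or hydrolytic loss of the ketene acetal competes.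
- Where the fallback runs: it replaces condensation and hydrosilylation by alkylation and soft enolisation, sets out from 13 (with dienolate 18 made from 17), and returns at 22.
- Sequence: NaBH4 reduces only the aldehyde of 13 to 1-[2,4-bis(benzyloxy)-3-(hydroxymethyl)-6-methoxy-5-methylphenyl]-2-methylpropan-1-one F6. PBr3 at 0 °C gives 1-[2,4-bis(benzyloxy)-3-(bromomethyl)-6-methoxy-5-methylphenyl]-2-methylpropan-1-one F7, which is used at once. α′-Alkylation of 18 with F7 at −78 °C gives 1-[2,6-bis(benzyloxy)-4-methoxy-3-methyl-5-(2-methylpropanoyl)phenyl]-5,5-dimethoxy-4-methylpent-4-en-3-one F8.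
- Final silylation: TESOTf/Et3N silylates the far more Lewis-basic vinylogous-carbonate carbonyl of F8 in preference to the twisted, hindered aryl ketone and gives 22.

**Step 8.**
- What may go wrong: chloride may demethylate the acylated dimethoxycarbenium ion faster than that ion loses its proton, which diverts the material to the β-keto ester level.
- Where the fallback runs: it avoids the ketene acetal altogether, sets out from 16, and returns at 17.
- Sequence: AlCl3-mediated addition of 16 to 1,1-dichloropropene gives 4,4,4-trichloro-3-methylbutan-2-one F9. Et3N dehydrochlorination gives 4,4-dichloro-3-methylbut-3-en-2-one F10. Two addition–elimination events with NaOMe in MeOH give 17.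

## Further compounds

F1 | step 14 | [4-methoxy-2,6-bis(methoxymethoxy)phenyl]trimethylsilane | COCOc1cc(OC)cc(OCOC)c1[Si](C)(C)C
F2 | step 14 | [4-methoxy-3-methyl-2,6-bis(methoxymethoxy)phenyl]trimethylsilane | COCOc1cc(OC)c(C)c(OCOC)c1[Si](C)(C)C
F3 | step 14 | 1-[6-methoxy-5-methyl-2,4-bis(methoxymethoxy)-3-(trimethylsilyl)phenyl]-3-methylbutan-1-one | COCOc1c([Si](C)(C)C)c(OCOC)c(C(=O)CC(C)C)c(OC)c1C
F4 | step 14 | 1-(2,4-dihydroxy-6-methoxy-5-methylphenyl)-3-methylbutan-1-one | COc1c(C)c(O)cc(O)c1C(=O)CC(C)C
F5 | step 14 | 1-[2,4-dihydroxy-3-(hydroxymethyl)-6-methoxy-5-methylphenyl]-2-methylpropan-1-one | COc1c(C)c(O)c(CO)c(O)c1C(=O)C(C)C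
F6 | step 10 | 1-[2,4-bis(benzyloxy)-3-(hydroxymethyl)-6-methoxy-5-methylphenyl]-2-methylpropan-1-one | COc1c(C)c(OCc2ccccc2)c(CO)c(OCc2ccccc2)c1C(=O)C(C)C
F7 | step 10 | 1-[2,4-bis(benzyloxy)-3-(bromomethyl)-6-methoxy-5-methylphenyl]-2-methylpropan-1-one | COc1c(C)c(OCc2ccccc2)c(CBr)c(OCc2ccccc2)c1C(=O)C(C)C
F8 | step 10 | 1-[2,6-bis(benzyloxy)-4-methoxy-3-methyl-5-(2-methylpropanoyl)phenyl]-5,5-dimethoxy-4-methylpent-4-en-3-one | COC(OC)=C(C)C(=O)CCc1c(OCc2ccccc2)c(C)c(OC)c(C(=O)C(C)C)c1OCc1ccccc1
F9 | step 8 | 4,4,4-trichloro-3-methylbutan-2-one | CC(=O)C(C)C(Cl)(Cl)Cl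
F10 | step 8 | 4,4-dichloro-3-methylbut-3-en-2-one | CC(=O)C(C)=C(Cl)Cl
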